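A closed flask, a plug-flow tube and a well-mixed tank at two mean residence times take the same charge, and I want to know which one delivers the most target.

| setting | east | west | south | Saturday's | Tuesday's | Sunday's | Thursday's |
|---|---|---|---|---|---|---|---|
| starting material | 0.30 M | 0.30 M | 0.30 M | 0.30 M | 0.30 M | 0.30 M | 0.30 M |
| protic impurity | 0.030 M | 0.030 M | 0.030 M | 0.0300 M | 0.0300 M | 0.0300 M | 0.0300 M |
| catalyst | 1.7 mM | 2.4 mM | 3.7 mM | 1.7 mM | 1.7 mM | 1.7 mM | 1.7 mM |
| added ligand | 3.1 mM | 3.1 mM | 3.1 mM | 3.1 mM | 3.1 mM | 3.1 mM | 3.1 mM |
| remark | run made earlier | run made earlier | run made earlier | plug flow through a tube for 12 h, no back-mixing | a single well-mixed tank run continuously and read at steady state, 60.0 h in it on average | a single well-mixed tank run continuously and read at steady state, 12 h in it on average | a closed flask charged with all of it at once and left for 12 h |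
| time |  |  |  | 12 h |  |  | 12 h |

| east: time / h | east: target / % | west: time / h | west: target / % | south: time / h | south: target / % |
|---|---|---|---|---|---|
| 1.00 | 0.8 | 0.417 | 1.4 | 0.500 | 3.8 |
| 1.33 | 1.6 | 1.00 | 1.2 | 0.833 | 6.3 |
| 2.00 | 1.2 | 2.00 | 3.7 | 1.33 | 10.3 |
| 3.00 | 3.4 | 3.00 | 5.1 | 2.00 | 14.6 |
| 5.00 | 5.1 | 4.00 | 8.4 | 3.00 | 21.4 |
| 8.00 | 7.6 | 6.00 | 12.3 | 5.00 | 31.1 |
| 12.0 | 10.2 | 8.00 | 14.5 | 8.00 | 44.4 |

(readings scatter by 0.5 percentage points)

- the stated concentrations are those of everything mixed, before any reaction; amounts are the same in each set-up
- the earlier runs were made in a closed, stirred flask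

* the set-up with the highest amount of target at the outlet or at the end, in percent of the starting material put in ("none" if the first two lie within 2 percentage points) (Saturday's / Tuesday's / Sunday's / Thursday's / none)
* amount of target at the outlet or at the end, in percent of the starting material put in, Saturday's
* amount of target at the outlet or at the end, in percent of the starting material put in, Tuesday's
* amount of target at the outlet or at the end, in percent of the starting material put in, Sunday's
* amount of target at the outlet or at the end, in percent of the starting material put in, Thursday's

A rate constant is the fraction of a material that reacts per hour, so I test one on the south run, which reaches 44.4 %. Read as first-order decay of the whole charge, that run gives 0.0789 h⁻¹ at 2.00 h and 0.0734 h⁻¹ at 8.00 h, so the constant drifts down. I assume that each protic impurity takes one starting material early, which leaves a working pool of 90.0 % of the charge. Read against that pool, the south run gives 0.0885 h⁻¹ and 0.0850 h⁻¹, which are level within the scatter of 0.5 percentage points.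

The set-ups share the east charge, so I carry one number: the pool constant, the pseudo-first-order fraction of the remaining pool that becomes target per hour, read from the last east reading as 0.0100 h⁻¹. Each slice of Saturday's tube ages like Thursday's flask, so I expect the east reading of 10.2 % from both.

A tank reacts at its outlet composition, so the pool it leaves unreacted is the pool divided by one plus the pool constant times the mean residence time. That gives 9.66 % for Sunday's tank, less than the flask, and 33.8 % for Tuesday's tank, more than either.

The forecast also names Tuesday's, with 10.3 % for Saturday's, 10.3 % for Thursday's and 9.5 % for Sunday's. For Tuesday's it gives 24 %, below my figure, on the ground of “slow catalyst loss”.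

The set-ups give 10.3 % for Saturday's, 10.3 % for Thursday's, 9.74 % for Sunday's and 34.0 % for Tuesday's, where the pool constant times the mean residence time is 0.601.

    catalyst + added ligand ⇌ idle complex, settled at all times (K = 9500 M⁻¹)
    starting material + catalyst → catalyst + target (k = 1.52 M⁻¹ min⁻¹)
    starting material + protic impurity → quenched substrate (k = 0.718 M⁻¹ min⁻¹)

On Saturday's charge, protic impurity has a half-life of 0.0536 h with starting material held at its charge, shorter than the 4.5 h of starting material by the catalytic step alone with catalyst as charged, and the charge of protic impurity is 10.0 % of the starting material. That catalytic figure counts no idle complex, the resting state, while the binding constant times the added ligand at the start is 29.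

The runs were computed for substances that don't exist; noise was put on by code.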